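**Plan**
Numbering used throughout (xenicane type): the ring oxygen bridges C1 and C4; C3 is the acyloxymethyl carbon on C4; C4a/C11a are the ring-fusion carbons; C5–C11 complete the carbocycle (C7 carbinol, C8=C9, exocyclic C11=C19); C12–C17 is the dienyl chain.
Retrosynthetic cuts, in order: C12=C13 (phosphonate olefination), C8=C9 (ring-closing metathesis), C9–C10 (allyl–vinyl coupling), the C3–O acyl bond, a temporary C1 carboxyl, then C1–O and C1–C11a in one event, C4–C12, C4–C4a and C11=C11a.
Forward: (S)-linalool supplies C5–C8; an Ireland–Claisen rearrangement joins it to a glycolate (C4–C4a); metathesis closes a 3,6-dihydro-2H-pyran (O, C19, C11, C11a, C4a, C4); the key step contracts it to the tetrahydrofuran; the nine-membered ring is closed next and the diene is added last.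
Enabling feature: ring O, C1, C11a and the exocyclic C11=C19 form a homoallyl ether (O–C1–C11a–C11=C19), the retron of a [2,3]-shift of an oxonium ylide whose allyl part is the O–C19–C11=C11a unit of a dihydropyran. The C3 hydroxymethyl on C4 carries the carbene as a diazoacetate, and its carbonyl carbon is later removed as CO2.
Stereochemistry: C7 from linalool; C4a by 1,3-chirality transfer from a CBS-derived carbinol; C4 by alkylation of the cyclic enolate anti to the C4a chain; C11a by the tethered ylide shift.

Key step: step 13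

Remark: (S)-(+)-linalool of high enantiomeric purity is assumed. C7 is carried through unchanged, so any erosion there would appear as a diastereomer after step 8.

**Route**

Step 1
Reactants: 1 (S)-(+)-linalool
Product: 2 (S)-linalool tert-butyldimethylsilyl (TBS) ether
Conditions: TBSOTf, 2,6-lutidine, CH2Cl2, 0 °C to rt
Reagents that add atoms: tert-butyldimethylsilyl trifluoromethanesulfonate, CC(C)(C)[Si](C)(C)OS(=O)(=O)C(F)(F)F
Why: Silyl triflate silylation of the tertiary alcohol should proceed cleanly; the bulky ether shields the neighbouring vinyl group in the later metathesis and prevents oxa-Michael addition after step 3.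

Step 2
Reactants: 2 (S)-linalool TBS ether
Product: 3 (4S)-4-(tert-butyldimethylsilyloxy)-4-methylhex-5-enal
Conditions: O3, CH2Cl2, −78 °C, Sudan Red 7B end-point indicator; then PPh3, −78 °C to rt
Reagents that add atoms: ozone, [O-][O+]=O
Why: Ozone attacks the electron-rich trisubstituted alkene far faster than the vinyl group on the quaternary carbon, so ozonolysis stopped at the indicator end point and reductive work-up should give the aldehyde (chemoselective ozonolysis).

Step 3
Reactants: 3 (4S)-4-(tert-butyldimethylsilyloxy)-4-methylhex-5-enal; 4 1-(triphenylphosphoranylidene)propan-2-one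
Product: 5 (3E,7S)-7-(tert-butyldimethylsilyloxy)-7-methylnona-3,8-dien-2-one
Conditions: toluene, 80 °C
Reagents that add atoms: none
Why: Wittig olefination with the stabilised ylide should give the (E)-enone.

Step 4
Reactants: 5 (3E,7S)-enone
Product: 6 (2R,3E,7S)-7-(tert-butyldimethylsilyloxy)-7-methylnona-3,8-dien-2-ol
Conditions: (S)-2-methyl-CBS-oxazaborolidine (15 mol %), catecholborane, toluene, −78 °C
Reagents that add atoms: none
Why: Corey–Bakshi–Shibata reduction: with the (S)-oxazaborolidine the alkenyl group acts as the large substituent and hydride is delivered to give the (R)-allylic alcohol, catecholborane at low temperature avoiding hydroboration.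

Step 5
Reactants: 7 2-methylenepropane-1,3-diol
Product: 8 2-[(tert-butyldimethylsilyloxy)methyl]prop-2-en-1-ol
Conditions: NaH (1.0 equiv), THF, 0 °C; TBSCl (1.0 equiv)
Reagents that add atoms: tert-butyldimethylsilyl chloride, CC(C)(C)[Si](C)(C)Cl
Why: The sparingly soluble monosodium alkoxide of the symmetric diol is silylated once (statistical mono-protection of a diol).

Step 6
Reactants: 8 mono-TBS diol; 9 bromoacetic acid
Product: 10 2-({2-[(tert-butyldimethylsilyloxy)methyl]prop-2-en-1-yl}oxy)acetic acid
Conditions: NaH (2.5 equiv), THF, 0 °C to 60 °C; buffered acidic work-up (pH 4)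
Reagents that add atoms: none
Why: Williamson etherification in which the sodium alkoxide displaces bromide from sodium bromoacetate.

Step 7
Reactants: 6 (2R,3E,7S)-allylic alcohol; 10 allyloxyacetic acid
Product: 11 (2R,3E,7S)-7-(TBS-oxy)-7-methylnona-3,8-dien-2-yl 2-({2-[(TBS-oxy)methyl]prop-2-en-1-yl}oxy)acetate
Conditions: DCC, DMAP (cat.), CH2Cl2, 0 °C to rt
Reagents that add atoms: none
Why: Steglich esterification joins the two fragments without touching the carbinol stereocentre.

Step 8
Reactants: 11 glycolate ester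
Product: 15 methyl (2R,3S,6S)-6-(TBS-oxy)-6-methyl-2-({2-[(TBS-oxy)methyl]prop-2-en-1-yl}oxy)-3-[(E)-prop-1-enyl]oct-7-enoate, via silyl ketene acetal 12 (not isolated), via trimethylsilyl ester 13 (not isolated), via carboxylic acid 14 (not isolated)
Conditions: LDA, TMSCl–Et3N, THF, −78 °C to rt; aq. citric acid; then MeI, K2CO3, DMF, rt
Reagents that add atoms: iodomethane, CI
Why: Ireland–Claisen rearrangement: in-situ silylation gives the chelation-derived (Z)-ketene acetal (and forestalls a [2,3]-Wittig shift of the allyloxy enolate), the chair transition state with the carbinol methyl equatorial transfers the (R)-carbinol chirality across the (E)-olefin to C4a (S) and sets C4 provisionally, and the acid is then methylated.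

Step 9
Reactants: 15 methyl ester
Product: 16 methyl (2R,3S)-3-[(3S)-3-(TBS-oxy)-3-methylpent-4-enyl]-5-[(TBS-oxy)methyl]-3,6-dihydro-2H-pyran-2-carboxylate
Conditions: second-generation Grubbs catalyst [RuCl2(=CHPh)(PCy3)(H2IMes)] (5 mol %), CH2Cl2 (5 mM), 40 °C
Reagents that add atoms: none
Why: Ring-closing metathesis between the propenyl group (propene is lost) and the 2-substituted allyl ether should form the trisubstituted C11=C11a olefin of the six-membered ring, the vinyl group on the fully substituted, TBS-shielded C7 being too hindered to compete at this temperature.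

Step 10
Reactants: 16 dihydropyran ester; 17 (chloromethoxy)triisopropylsilane
Product: 18 methyl (2S,3S)-3-[(3S)-3-(TBS-oxy)-3-methylpent-4-enyl]-5-[(TBS-oxy)methyl]-2-[(triisopropylsilyloxy)methyl]-3,6-dihydro-2H-pyran-2-carboxylate (ester cis to the C3 side chain)
Conditions: LDA, THF, −78 °C; then 17, DMPU, −78 to −40 °C
Reagents that add atoms: none
Why: Alkylation of the cyclic α-alkoxy ester enolate with the chloromethyl ether: allylic strain with the exocyclic enolate puts the C4a side chain pseudoaxial, so the electrophile should enter anti to it and fix the C4 quaternary centre with the ester cis and the new CH2OTIPS (C12) trans to that chain, while a [2,3]-Wittig shift is geometrically impossible inside the ring.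

Step 11
Reactants: 18 quaternary dihydropyran ester
Product: 19 dihydropyran alcohol, [(2R,3S)-2-(hydroxymethyl)] analogue of 18 (CH2OH cis to the C3 side chain)
Conditions: LiAlH4, THF, 0 °C
Reagents that add atoms: none
Why: Hydride reduction of the hindered ester (LiAlH4 reduction) gives the neopentyl alcohol on the face of the C4a chain, and silyl ethers and alkenes are inert.

Step 12
Reactants: 19 dihydropyran alcohol; 20 bromoacetyl bromide
Product: 22 diazoacetate of 19, via bromoacetate 21 (not isolated)
Conditions: 20, pyridine, CH2Cl2, 0 °C; then TsNHNHTs, DBU, THF, 0 °C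
Reagents that add atoms: N,N'-bis(4-methylphenylsulfonyl)hydrazine, Cc1ccc(cc1)S(=O)(=O)NNS(=O)(=O)c1ccc(C)cc1
Why: Acylation of the neopentyl alcohol followed by displacement of bromide with N,N'-ditosylhydrazine and base-induced loss of two sulfinate units should give the diazoacetate under mild conditions that leave the silyl ethers and alkenes alone (bromoacetate-to-diazoacetate conversion).

Step 13
Reactants: 22 diazoacetate
Product: 24 bridged lactone (3,8-dioxabicyclo[3.2.1]octan-2-one core: the tetrahydrofuran with its C1 carboxyl lactonised onto the C3 oxygen; C11a bears the 3-(TBS-oxy)prop-1-en-2-yl group trans to the C4a chain), via oxonium ylide 23 (not isolated)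
Conditions: Cu(hfacac)2 [Cu(CF3COCHCOCF3)2] (5 mol %), CH2Cl2, reflux, slow addition of 22
Reagents that add atoms: none
Why: Proposed new method: loss of N2 from 22 at copper should give an electrophilic carbenoid at C1 that is attacked by the ring oxygen of the dihydropyran (closure of a six-membered 1,4-dioxan-2-one ring by O-to-carbenoid attack, which makes the C1–O bond) to form oxonium ylide 23, and C1 should then bond to C11a in a suprafacial [2,3]-sigmatropic shift while the O–C19 bond breaks, so that the six-membered ring contracts to the tetrahydrofuran (five-centre envelope transition state, with the O–C19–C11=C11a array held cisoid by the ring) and C11=C19 emerges as the exocyclic methylene. The closest known reaction types are the copper- or rhodium-catalysed oxonium ylide formation–[2,3]-rearrangement of allyl ethers tethered to diazoketones and diazoacetates and the [2,3]-ring contraction of 1,2,3,6-tetrahydropyridinium ylides to 3-vinylpyrrolidines; an endocyclic allyl ether contracted through a lactone-bridged ylide has not been shown. C11a is controlled by the tether: only the ylide in which C1 sits on the face of the C3 arm can reach C11a, C1 is delivered to that face and C11 is pushed to the opposite one, trans to C5 (the trans ring fusion), whereas the temporary C1 centre is fixed cis to C3 by the lactone bridge. The step needs ylide formation to win over C–H insertion and cyclopropanation and the [2,3]-shift to win over a [1,2]-shift; the electrophilic Cu(hfacac)2 catalyst, the six-membered approach to the Lewis-basic ring oxygen, the lack of any alkene on C4 and the pre-organised allyl ether should secure this.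

Step 14
Reactants: 24 bridged lactone
Product: 26 tetrahydrofuran alcohol (C1 now CH2, free C3–OH, C12–OTIPS, C7–OTBS, primary allylic OTBS), via lithium carboxylate 25 (not isolated)
Conditions: LiOH·H2O, THF/H2O, rt; solvent exchange; 9-mesityl-10-methylacridinium tetrafluoroborate (5 mol %), PhSSPh (10 mol %), CF3CH2OH, 450 nm LEDs, rt
Reagents that add atoms: none
Why: Saponification of the strained bridged lactone followed by acridinium photoredox hydrodecarboxylation (carboxylate oxidation, loss of CO2, hydrogen-atom transfer from thiophenol to the α-alkoxy C1 radical) should remove the tether carbon without acidifying the hydroxy acid, and the temporary C1 stereocentre disappears.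

Step 15
Reactants: 26 tetrahydrofuran alcohol; 27 nonadecanoic acid
Product: 28 C3 nonadecanoate of 26
Conditions: DCC, DMAP, CH2Cl2, rt
Reagents that add atoms: none
Why: Carbodiimide (Steglich) esterification of the only free hydroxyl, the neopentyl C3–OH, installs the nonadecanoate.

Step 16
Reactants: 28 nonadecanoate
Product: 29 primary allylic alcohol (C10–OH; C7–OTBS and C12–OTIPS retained)
Conditions: camphorsulfonic acid (10 mol %), MeOH/CH2Cl2, 0 °C
Reagents that add atoms: none
Why: Acid-catalysed methanolysis (selective desilylation) should cleave the unhindered primary allylic TBS ether much faster than the tertiary TBS and the neopentyl TIPS ethers, and the ester is untouched at 0 °C.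

Step 17
Reactants: 29 allylic alcohol
Product: 30 allylic methyl carbonate
Conditions: ClCO2Me, pyridine, CH2Cl2, 0 °C
Reagents that add atoms: methyl chloroformate, COC(=O)Cl
Why: Acylation of the primary allylic alcohol with methyl chloroformate (carbonate formation), to which the tertiary silyl ether and the ester are inert.

Step 18
Reactants: 30 allylic methyl carbonate; 31 tributyl(vinyl)stannane
Product: 32 skipped diene (C11a bears the penta-1,4-dien-2-yl group)
Conditions: Pd2(dba)3 (2.5 mol %), P(2-furyl)3 (10 mol %), DMF, 50 °C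
Reagents that add atoms: none
Why: Ionisation of the carbonate by zerovalent palladium gives a 2-substituted π-allyl complex whose two CH2 termini are equivalent, so transmetalation from tin and reductive elimination can only give the 1,4-diene (Stille-type allyl–vinyl coupling under neutral conditions).

Step 19
Reactants: 32 skipped diene
Product: 33 diol (free C7–OH and C12–OH)
Conditions: HF·pyridine, pyridine, THF, 0 °C to rt
Reagents that add atoms: none
Why: Buffered hydrogen fluoride (fluoride desilylation) should remove the tertiary TBS and the primary TIPS groups without ionising the tertiary allylic alcohol or cleaving the ester, and the product is oxidised at once because its free C12 hydroxyl sits 1,3 to the C3 ester.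

Step 20
Reactants: 33 diol
Product: 34 C12 aldehyde
Conditions: Dess–Martin periodinane, NaHCO3, CH2Cl2, 0 °C
Reagents that add atoms: none
Why: Dess–Martin oxidation converts the only primary alcohol into the non-enolisable aldehyde, leaves the tertiary allylic alcohol alone and removes the hydroxyl that could accept the nonadecanoyl group by 1,3-migration.

Step 21
Reactants: 34 aldehyde
Product: 35 nine-membered-ring aldehyde ((Z)-C8=C9, trans-fused to the tetrahydrofuran)
Conditions: second-generation Grubbs catalyst (15 mol %), 1,4-benzoquinone (cat.), toluene (1 mM), 80 °C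
Reagents that add atoms: none
Why: Ring-closing metathesis in which the catalyst should load on the unhindered allyl terminus and close onto the vinyl group of the free tertiary allylic alcohol at high dilution, the nine-membered ring being able to hold only the (Z)-olefin and the trans-fused tetrahydrofuran holding the two chains within reach.

Step 22
Reactants: 35 nine-membered-ring aldehyde; 36 diethyl (3-methylbut-2-en-1-yl)phosphonate
Product: 37 CNP0120482.1 (target)
Conditions: 36 (3 equiv), n-BuLi (2.9 equiv), THF, −78 °C; then 35, −78 to 0 °C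
Reagents that add atoms: none
Why: Horner–Wadsworth–Emmons-type olefination with the lithiated allylic phosphonate, which reacts at its α-carbon with the hindered aldehyde faster than with the ester and should give the (E)-C12=C13 bond of the conjugated diene, the extra base only deprotonating the tertiary hydroxyl.

**Compound list**
1 | (S)-(+)-linalool | C=C[C@@](C)(O)CCC=C(C)C | starting material
2 | (S)-linalool TBS ether | C=C[C@@](C)(O[Si](C)(C)C(C)(C)C)CCC=C(C)C | intermediate
3 | (4S)-4-(TBS-oxy)-4-methylhex-5-enal | C=C[C@@](C)(O[Si](C)(C)C(C)(C)C)CCC=O | intermediate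
4 | 1-(triphenylphosphoranylidene)propan-2-one | CC(=O)C=P(c1ccccc1)(c1ccccc1)c1ccccc1 | starting material
5 | (3E,7S)-7-(TBS-oxy)-7-methylnona-3,8-dien-2-one | C=C[C@@](C)(O[Si](C)(C)C(C)(C)C)CC/C=C/C(C)=O | intermediate
6 | (2R,3E,7S)-7-(TBS-oxy)-7-methylnona-3,8-dien-2-ol | C=C[C@@](C)(O[Si](C)(C)C(C)(C)C)CC/C=C/[C@@H](C)O | intermediate
7 | 2-methylenepropane-1,3-diol | C=C(CO)CO | starting material
8 | 2-[(TBS-oxy)methyl]prop-2-en-1-ol | C=C(CO)CO[Si](C)(C)C(C)(C)C | intermediate
9 | bromoacetic acid | OC(=O)CBr | starting material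
10 | 2-({2-[(TBS-oxy)methyl]prop-2-en-1-yl}oxy)acetic acid | OC(=O)COCC(=C)CO[Si](C)(C)C(C)(C)C | intermediate
11 | glycolate ester of 6 with 10 | C=C[C@@](C)(O[Si](C)(C)C(C)(C)C)CC/C=C/[C@@H](C)OC(=O)COCC(=C)CO[Si](C)(C)C(C)(C)C | intermediate
12 | (Z)-trimethylsilyl ketene acetal of 11 | C=C[C@@](C)(O[Si](C)(C)C(C)(C)C)CC/C=C/[C@@H](C)O/C(O[Si](C)(C)C)=C/OCC(=C)CO[Si](C)(C)C(C)(C)C | intermediate
13 | trimethylsilyl ester of acid 14 | C=C[C@@](C)(O[Si](C)(C)C(C)(C)C)CC[C@H]([C@@H](OCC(=C)CO[Si](C)(C)C(C)(C)C)C(=O)O[Si](C)(C)C)/C=C/C | intermediate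
14 | (2R,3S,6S)-6-(TBS-oxy)-6-methyl-2-({2-[(TBS-oxy)methyl]allyl}oxy)-3-[(E)-prop-1-enyl]oct-7-enoic acid | C=C[C@@](C)(O[Si](C)(C)C(C)(C)C)CC[C@H]([C@@H](OCC(=C)CO[Si](C)(C)C(C)(C)C)C(=O)O)/C=C/C | intermediate
15 | methyl ester of 14 | C=C[C@@](C)(O[Si](C)(C)C(C)(C)C)CC[C@H]([C@@H](OCC(=C)CO[Si](C)(C)C(C)(C)C)C(=O)OC)/C=C/C | intermediate
16 | methyl (2R,3S)-3-[(3S)-3-(TBS-oxy)-3-methylpent-4-enyl]-5-[(TBS-oxy)methyl]-3,6-dihydro-2H-pyran-2-carboxylate | C=C[C@@](C)(O[Si](C)(C)C(C)(C)C)CC[C@H]1C=C(CO[Si](C)(C)C(C)(C)C)CO[C@H]1C(=O)OC | intermediate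
17 | (chloromethoxy)triisopropylsilane | ClCO[Si](C(C)C)(C(C)C)C(C)C | starting material
18 | methyl (2S,3S)-2-[(TIPS-oxy)methyl] dihydropyran-2-carboxylate (ester cis to the C3 chain) | C=C[C@@](C)(O[Si](C)(C)C(C)(C)C)CC[C@H]1C=C(CO[Si](C)(C)C(C)(C)C)CO[C@@]1(CO[Si](C(C)C)(C(C)C)C(C)C)C(=O)OC | intermediate
19 | (2R,3S)-2-(hydroxymethyl) dihydropyran (alcohol from 18) | C=C[C@@](C)(O[Si](C)(C)C(C)(C)C)CC[C@H]1C=C(CO[Si](C)(C)C(C)(C)C)CO[C@@]1(CO[Si](C(C)C)(C(C)C)C(C)C)CO | intermediate
20 | bromoacetyl bromide | BrCC(Br)=O | starting material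
21 | bromoacetate of 19 | C=C[C@@](C)(O[Si](C)(C)C(C)(C)C)CC[C@H]1C=C(CO[Si](C)(C)C(C)(C)C)CO[C@@]1(CO[Si](C(C)C)(C(C)C)C(C)C)COC(=O)CBr | intermediate
22 | diazoacetate of 19 | C=C[C@@](C)(O[Si](C)(C)C(C)(C)C)CC[C@H]1C=C(CO[Si](C)(C)C(C)(C)C)CO[C@@]1(CO[Si](C(C)C)(C(C)C)C(C)C)COC(=O)C=[N+]=[N-] | intermediate
23 | bicyclic oxonium ylide (C1 on the ring oxygen, lactone ring to C3) | C=C[C@@](C)(O[Si](C)(C)C(C)(C)C)CC[C@H]1C=C(CO[Si](C)(C)C(C)(C)C)C[O+]2[CH-]C(=O)OC[C@@]12CO[Si](C(C)C)(C(C)C)C(C)C | intermediate
24 | bridged lactone (tetrahydrofuran with C1–CO–O–C3 bridge) | C=C[C@@](C)(O[Si](C)(C)C(C)(C)C)CC[C@H]1[C@H](C(=C)CO[Si](C)(C)C(C)(C)C)[C@@H]2O[C@@]1(CO[Si](C(C)C)(C(C)C)C(C)C)COC2=O | intermediate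
25 | lithium C1-carboxylate with free C3–OH | C=C[C@@](C)(O[Si](C)(C)C(C)(C)C)CC[C@H]1[C@H](C(=C)CO[Si](C)(C)C(C)(C)C)[C@@H](C(=O)[O-])O[C@@]1(CO[Si](C(C)C)(C(C)C)C(C)C)CO.[Li+] | intermediate
26 | tetrahydrofuran alcohol (free C3–OH) | C=C[C@@](C)(O[Si](C)(C)C(C)(C)C)CC[C@H]1[C@H](C(=C)CO[Si](C)(C)C(C)(C)C)CO[C@@]1(CO[Si](C(C)C)(C(C)C)C(C)C)CO | intermediate
27 | nonadecanoic acid | CCCCCCCCCCCCCCCCCCC(=O)O | starting material
28 | C3 nonadecanoate of 26 | C=C[C@@](C)(O[Si](C)(C)C(C)(C)C)CC[C@H]1[C@H](C(=C)CO[Si](C)(C)C(C)(C)C)CO[C@@]1(CO[Si](C(C)C)(C(C)C)C(C)C)COC(=O)CCCCCCCCCCCCCCCCCC | intermediate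
29 | primary allylic alcohol | C=C[C@@](C)(O[Si](C)(C)C(C)(C)C)CC[C@H]1[C@H](C(=C)CO)CO[C@@]1(CO[Si](C(C)C)(C(C)C)C(C)C)COC(=O)CCCCCCCCCCCCCCCCCC | intermediate
30 | allylic methyl carbonate | C=C[C@@](C)(O[Si](C)(C)C(C)(C)C)CC[C@H]1[C@H](C(=C)COC(=O)OC)CO[C@@]1(CO[Si](C(C)C)(C(C)C)C(C)C)COC(=O)CCCCCCCCCCCCCCCCCC | intermediate
31 | tributyl(vinyl)stannane | C=C[Sn](CCCC)(CCCC)CCCC | starting material
32 | skipped diene (penta-1,4-dien-2-yl on C11a) | C=C[C@@](C)(O[Si](C)(C)C(C)(C)C)CC[C@H]1[C@H](C(=C)CC=C)CO[C@@]1(CO[Si](C(C)C)(C(C)C)C(C)C)COC(=O)CCCCCCCCCCCCCCCCCC | intermediate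
33 | diol (C7–OH, C12–OH) | C=C[C@@](C)(O)CC[C@H]1[C@H](C(=C)CC=C)CO[C@@]1(CO)COC(=O)CCCCCCCCCCCCCCCCCC | intermediate
34 | C12 aldehyde | C=C[C@@](C)(O)CC[C@H]1[C@H](C(=C)CC=C)CO[C@@]1(C=O)COC(=O)CCCCCCCCCCCCCCCCCC | intermediate
35 | nine-membered-ring aldehyde | C=C1C/C=C\[C@@](C)(O)CC[C@H]2[C@H]1CO[C@@]2(C=O)COC(=O)CCCCCCCCCCCCCCCCCC | intermediate
36 | diethyl (3-methylbut-2-en-1-yl)phosphonate | CCOP(=O)(CC=C(C)C)OCC | starting material
37 | CNP0120482.1 | C=C1C/C=C\[C@@](C)(O)CC[C@H]2[C@H]1CO[C@@]2(/C=C/C=C(C)C)COC(=O)CCCCCCCCCCCCCCCCCC | target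

**Totals**
Total step count: 22. Longest linear sequence: 20 steps (steps 1–4 and 7–22 from (S)-linalool; steps 5 and 6 make fragment 10).

**Steps most likely to fail**

1. Step 13 (key step). The carbenoid may be diverted to C–H insertion or cyclopropanation, or ylide 23 may revert or collapse by a [1,2]-shift. Fallback by known chemistry, setting out from 18 and coming back at 26: the ring contraction is replaced by a radical cyclisation that also delivers C1 from the ring oxygen (acyclic delivery, for example conjugate addition, would be expected to give the C11a epimer).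
 - Allylic oxidation of 18 at C19 (CrO3, 3,5-dimethylpyrazole) would give the unsaturated δ-lactone F1.
 - DIBAL-H and then NaBH4/CeCl3 would open it to the tertiary alcohol/allylic alcohol F2, with the C19 hydroxymethyl cis to C4a.
 - (PhS)2/PBu3 would turn the allylic hydroxyl into the phenyl sulfide F3.
 - The tertiary alkoxide (NaH) would be alkylated with chloromethyl phenyl selenide to give F4.
 - Bu3SnH/AIBN would then generate the O–CH2 radical, which should close 5-exo onto C11a through a chair-like transition state with the C5 chain equatorial (C4a/C11a trans) and expel the phenylthio group from C19, leaving the exocyclic methylene in ester F5.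
 - LiAlH4 reduction of F5 gives 26.

2. Step 21. Oligomerisation through the allyl group, closure of a seven-membered ring through the C11=C19 methylene, or double-bond migration in the skipped diene may compete with nine-membered ring closure. Fallback, setting out from 33 and coming back at 35: a temporary tether.
 - Diol 33 would be bridged between the C7 and C12 oxygens with 1,3-dichloro-1,1,3,3-tetraisopropyldisiloxane (AgOTf, 2,6-lutidine) to give F6, in which the C7 carbinol is held over the face of the tetrahydrofuran that carries C11.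
 - Metathesis of F6 would close the same C8=C9 bond in this pre-organised setting to give F7.
 - HF·pyridine releases the ring-closed diol F8, and Dess–Martin oxidation gives 35.

3. Step 14. The hydroxy acid may relactonise to 24 before decarboxylation, or the excited acridinium may oxidise an alkene instead of the carboxylate. Fallback, setting out from 24 (through salt 25) and coming back at 26: oxidative instead of reductive decarboxylation.
 - Pb(OAc)4 (or anodic oxidation) would convert the carboxylate into the C1 oxocarbenium ion, which the neighbouring C3 hydroxyl traps as the bicyclic acetal F9.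
 - DIBAL-H should then open the acetal at the less hindered C1–O(C3) bond and give 26.

Further compounds
F1 | step 13 | unsaturated δ-lactone (C19 oxidised to C=O) of 18 | C=C[C@@](C)(O[Si](C)(C)C(C)(C)C)CC[C@H]1C=C(CO[Si](C)(C)C(C)(C)C)C(=O)O[C@@]1(CO[Si](C(C)C)(C(C)C)C(C)C)C(=O)OC
F2 | step 13 | ring-opened tertiary alcohol with allylic C19 alcohol cis to C4a | C=C[C@@](C)(O[Si](C)(C)C(C)(C)C)CC[C@@H](/C=C(\CO)CO[Si](C)(C)C(C)(C)C)[C@](O)(CO[Si](C(C)C)(C(C)C)C(C)C)C(=O)OC
F3 | step 13 | allylic phenyl sulfide of F2 | C=C[C@@](C)(O[Si](C)(C)C(C)(C)C)CC[C@@H](/C=C(\CSc1ccccc1)CO[Si](C)(C)C(C)(C)C)[C@](O)(CO[Si](C(C)C)(C(C)C)C(C)C)C(=O)OC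
F4 | step 13 | (phenylselanyl)methyl ether of F3 | C=C[C@@](C)(O[Si](C)(C)C(C)(C)C)CC[C@@H](/C=C(\CSc1ccccc1)CO[Si](C)(C)C(C)(C)C)[C@](OC[Se]c1ccccc1)(CO[Si](C(C)C)(C(C)C)C(C)C)C(=O)OC
F5 | step 13 | tetrahydrofuran methyl ester (C3 at ester level) | C=C[C@@](C)(O[Si](C)(C)C(C)(C)C)CC[C@H]1[C@H](C(=C)CO[Si](C)(C)C(C)(C)C)CO[C@@]1(CO[Si](C(C)C)(C(C)C)C(C)C)C(=O)OC
F6 | step 21 | disiloxane-bridged diene (O7 and O12 tethered) | C=C[C@]2(C)CC[C@H]1[C@H](C(=C)CC=C)CO[C@@]1(CO[Si](C(C)C)(C(C)C)O[Si](C(C)C)(C(C)C)O2)COC(=O)CCCCCCCCCCCCCCCCCC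
F7 | step 21 | disiloxane-bridged nine-membered ring | C=C1C/C=C\[C@]3(C)CC[C@H]2[C@H]1CO[C@@]2(CO[Si](C(C)C)(C(C)C)O[Si](C(C)C)(C(C)C)O3)COC(=O)CCCCCCCCCCCCCCCCCC
F8 | step 21 | nine-membered-ring diol | C=C1C/C=C\[C@@](C)(O)CC[C@H]2[C@H]1CO[C@@]2(CO)COC(=O)CCCCCCCCCCCCCCCCCC
F9 | step 14 | bicyclic acetal (C1 bonded to the ring oxygen and to the C3 oxygen) | C=C[C@@](C)(O[Si](C)(C)C(C)(C)C)CC[C@H]1[C@H](C(=C)CO[Si](C)(C)C(C)(C)C)[C@@H]2O[C@@]1(CO[Si](C(C)C)(C(C)C)C(C)C)CO2
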